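Remark on the chemistry: the target is treated as the enol tautomer drawn (a 3,5-dihydroxycyclohexa-2,4-dien-1-one); its enol forms interconvert and all descriptors refer to this tautomer. (S)-Limonene, (R)-but-3-en-2-ol and (R)-2-methylbutanoic acid are taken as commercial, enantiomerically enriched materials.

Numbering used: ring A as in the name of the target 24 (C1 ketone, C2 acyl-bearing, C3 and C5 enol carbons, C4 link-bearing, C6 quaternary); ring B as C1′ (bears the link), C2′ (carbinol), C5′ (bears isopropenyl).

## Analysis of the target

The target is a dearomatised acylphloroglucinol: ring A, a cyclohexane-1,3,5-trione in its dienol form, is joined through one CH2 group at C4 to ring B, a cyclopentane. Ring A is fully substituted: C6 is a quaternary stereocentre (R) carrying methyl and 3-methylbut-2-enyl between the carbonyl carbons C1 and C5, and C2 carries a (2R)-2-methylbutanoyl group. Ring B has three contiguous stereocentres, C1′ (R), C2′ (S, tertiary carbinol with methyl) and C5′ (S, isopropenyl); the link is trans to the isopropenyl group and cis to the hydroxyl. The five stereocentres form three sets that cannot relay configuration to one another (C6, the ring B triad, the side-chain centre), so each needs its own source of chirality. The sensitive groups are the tertiary alcohol (five atoms from an enol carbon, so it can close to a cyclic enol ether or eliminate under acid), the isopropenyl and prenyl alkenes, the acidic enolised tricarbonyl and the epimerisable CH next to the side-chain ketone. The central difficulty is C6: it is stereogenic only because C1 and C5 have different neighbours (C2 and C4), so it must be built with two carbonyl groups that already differ, and a ring A intermediate lacking the C4 substituent would be achiral. The strategy rests on C6 being bonded to the CH2 of a CH2–CH=C unit and to two carbonyl carbons, which is the pattern formed when the enolate of an allyl acetoacetate rearranges; the C6–CH2 bond can therefore be made suprafacially from an allylic C–O stereocentre.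

## Retrosynthetic reasoning

**Acyl group.** The bond from ring A C2 to the side-chain carbonyl is cut first, giving trione 21 and acid 22. C2 is the only unsubstituted carbon between two carbonyls, so the acylation has one position to go to. It is placed last because the acylated tricarbonyl is the most acidic compound of the route and the α-stereocentre of 22 should see as few basic steps as possible.

**Ring A.** Trione 21 is opened at C4–C5 and at C2–C3, leading through the open-chain hydroxy diketo ester 20 to keto ester 8 and lactone 19. Each cut separates a carbonyl carbon from an enolisable carbon, so the forward reactions are an enolate acylation and a Dieckmann closure. The cuts leave C6 with both carbonyls attached: the ester of 8 becomes C5, its acetyl group becomes C1 and C2. The lactone carbonyl and α-carbon of 19 become C3 and C4, and the ring B tertiary oxygen serves as the leaving group, so it needs no protecting group. Which carbonyl of 8 is ester and which is ketone decides the configuration at C6 in ring A.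

**Prenyl group.** Keto ester 8 is traced to crotyl ester 6 and alkene 7 by exchange of alkene ends, and 6 to acid 5 by ester formation. The detour through crotyl is needed because only a secondary allylic ester has a carbinol stereocentre to transfer; a dimethylallyl ester has none.

**Quaternary carbon (key disconnection).** Acid 5 is cut at the bond between the quaternary carbon and the allylic CH2 in a [3,3] sense, leading to dienolate 4 of ester 3. One step then delivers the quaternary carbon with its carboxyl and acetyl groups and converts the C–O stereocentre of the allylic ester into the C–C stereocentre. The forward reaction must pass through one enolate geometry and one chair.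

**Ester 3.** It is cut at the acyl–oxygen bond to acetoacetate 1 and alcohol 2; the forward ester exchange does not touch the carbinol centre.

**Lactone 19.** The acyl–oxygen bond is opened to hydroxy ester 18, and 18 is traced to enoate 17 by removing two hydrogens from the chain. This puts an alkene next to C1′ and makes the C1′–H bond accessible from an allylic epoxide.

**C1′–H bond.** Enoate 17 is traced to epoxy enoate 16 by replacing the C1′–H bond with the epoxide C–O bond of opposite configuration. The forward reaction is a substitution with inversion, so the epoxide face fixes both C1′ and C2′.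

**Chain and epoxide.** Epoxy enoate 16 is cut at its alkene to epoxy aldehyde 14 and ylide 15, and 14 is traced to enal 13 by removing the epoxide oxygen. The forward epoxidation is controlled by the neighbouring C5′ substituent.

**Ring B carbons.** Enal 13 is opened at the C1′=C2′ bond to keto aldehyde 12 (aldol condensation forward), and 12 is traced via diol 11 and epoxide 10 to terpene 9 by reclosing the cleaved ring alkene. Terpene 9 already holds all ten carbons of ring B with its methyl and isopropenyl groups, and its stereocentre becomes C5′.

## Alternatives that were turned down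

**Alternative 1:** Ring A is cut between C1 and C2, leading to the linear triketo ester A1, which already carries the 2-methylbutanoyl ketone and has the tertiary alcohol as a silyl ether. Forward, Mg(OMe)2 or NaOMe enolises the carbon of A1 flanked by a chain ketone and the side-chain carbonyl; it attacks the methyl ester on the quaternary carbon and closes ring A to the triethylsilyl ether of the target A2.
- For: the nucleophile is a doubly activated carbon, so the closure is monoanion chemistry under mild base, it mirrors the biosynthesis, and no late C-acylation is needed. On the ring closure itself this is stronger than the polyanion Dieckmann of step 12.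
- Against: the closure creates no stereocentre. The quaternary carbon must already be in A1, so an enantioenriched α,α-disubstituted β-keto ester is still required, and ring B must in addition be attached to a carbon between two ketones. A1 carries that epimerisable CH and the side-chain centre through enolising alkoxide conditions, its non-enolisable β-keto ester is open to retro-Claisen cleavage, O-cyclisation can compete, and A2 still needs desilylation next to the acid-sensitive tricarbonyl.
- Comparison: the chosen route gives a defined origin for the quaternary centre, uses the tertiary oxygen as leaving group instead of protecting it, and joins two fragments of similar size in one operation.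

**Alternative 2:** No skeletal bond is cut; the quaternary centre is traced to the prochiral dione A3, whose two carbonyl groups are enantiotopic. Forward, baker's yeast or a ketoreductase reduces one of them and gives the hydroxy ketone A4 with the quaternary carbon fixed.
- For: this is among the best-established routes to a quaternary centre between two carbonyl carbons, and the selectivity comes from an enzyme rather than an enolate geometry. On certainty of stereocontrol it is stronger than step 2.
- Against: A4 has only two of the three ring A oxygens. The carbinol must be reoxidised, a third oxygen introduced at the carbon opposite the quaternary centre, the β-branched ring B unit attached and the acyl group added. Any intermediate with three equivalent carbonyls and no C4 substituent is achiral, so the order of these redox steps is tightly constrained.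
- Comparison: more secure stereochemistry, much poorer step economy. The chosen strategy delivers the quaternary carbon already bonded to a distinct ester and ketone at the final oxidation level, with the prenyl precursor attached.

**Alternative 3:** Ring B is opened at the C1′–C5′ bond and the C2′–O bond, leading to the acyclic hydroxygeranyl trione A5. Forward, [Ir(cod)Cl]2 with a chiral ligand ionises the terminal allylic alcohol of A5; the 2,3-alkene attacks the allyl terminus (C1′–C5′ bond, isopropenyl unveiled) and the tertiary cation at C2′ is captured by the adjacent ring A enol oxygen, giving the cis-fused tricyclic enol ether A6.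
- For: it follows the likely biogenesis, makes ring B and its three stereocentres in one step, and the chain of A5 can be attached by simple allylic C-alkylation. For ring B it is clearly shorter than the seven steps to lactone 19.
- Against: A6 is not the target. The tertiary oxygen is locked in a vinylogous ester, and opening a tertiary alkyl enol ether means acid that ionises the tertiary C–O bond (elimination or reclosure) or base that attacks the tricarbonyl. Three new centres would be set relative to a remote quaternary centre by catalyst control alone, and two enol oxygens compete for the cation.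
- Comparison: the chosen route never forms this ether; the tertiary oxygen is the lactone oxygen of 19 and is released as an alkoxide in step 12, and the ring B centres come from terpene 9 and two stereospecific steps.

Key step: step 2

## Route

Step 1
Reactants: 1 ethyl 2-methyl-3-oxobutanoate; 2 (R)-but-3-en-2-ol
Product: 3 (2R)-but-3-en-2-yl 2-methyl-3-oxobutanoate (both α-epimers)
Conditions: 1 (1.5 equiv), DMAP (0.3 equiv), 5 Å MS, PhMe, reflux
Reagents that add atoms: none
Why: DMAP-catalysed transesterification of a β-keto ester (acylketene or acylpyridinium pathway), driven by trapping ethanol on the sieves; the carbinol C–O bond of 2 is not broken, so (R) is retained, and the α-epimer mixture is irrelevant because that carbon is enolised next.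

Step 2
Reactants: 3 (2R)-but-3-en-2-yl 2-methyl-3-oxobutanoate
Product: 5 (2S,4E)-2-acetyl-2-methylhex-4-enoic acid, via dilithium dienolate 4 (not isolated)
Conditions: LiN(iPr)2 (2.2 equiv), THF, −78 → 25 °C; cold 1 M HCl, 0 °C
Reagents that add atoms: none
Why: Two equivalents of lithium diisopropylamide remove the proton between the carbonyls and then one from the acetyl methyl group, giving dienolate 4, whose ester half is an electron-rich enolate that undergoes a [3,3]-sigmatropic shift far more readily than the monoanion and ends as a carboxylate, so the carboxyl carbon is kept. The closest known reaction types are the ester-dienolate Carroll rearrangement and the Ireland–Claisen rearrangement of secondary allylic esters with 1,3-chirality transfer. No ring is closed; one C–C bond (quaternary carbon to the allyl terminus) and one stereocentre are formed. In the chair transition state the methyl group on the carbinol carbon is pseudo-equatorial, which fixes the allyl face that is attacked and gives the (E)-alkene. The enolate face is fixed by the enolate geometry: lithium bridges the two enolate oxygens, so the α-methyl group is cis to the allylic ester oxygen and pseudo-axial, and the enolised acetyl arm is pseudo-equatorial. With the (R) carbinol this combination places the crotyl group on the face that gives the (S) acid 5. The step needs a single enolate geometry and a chair rather than a boat; chelation and the equatorial preference of the methyl group should secure both. The product stays a carboxylate–enolate dianion until the cold acidic quench, which should suppress decarboxylation.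

Step 3
Reactants: 5 (2S,4E)-2-acetyl-2-methylhex-4-enoic acid
Product: 6 methyl (2S,4E)-2-acetyl-2-methylhex-4-enoate
Conditions: Me3SiCHN2, PhMe/MeOH (4:1), 0 °C, crude 5 used at once
Reagents that add atoms: trimethylsilyldiazomethane, C[Si](C)(C)C=[N+]=[N-]
Why: Diazoalkane esterification at 0 °C (protonation of the diazo carbon by the acid, methyl transfer to the carboxylate), so the α,α-disubstituted β-keto acid is never warmed and should not decarboxylate; the stereocentre has no hydrogen and is not at risk.

Step 4
Reactants: 6 methyl (2S,4E)-2-acetyl-2-methylhex-4-enoate; 7 2-methylbut-2-ene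
Product: 8 methyl (2S)-2-acetyl-2,5-dimethylhex-4-enoate
Conditions: (H2IMes)(PCy3)Cl2Ru=CHPh (second-generation Grubbs catalyst, 3 mol %), 7 (excess), CH2Cl2, 40 °C, sealed vessel
Reagents that add atoms: none
Why: Olefin cross-metathesis of the 1,2-disubstituted crotyl alkene with a large excess of the trisubstituted alkene 7 exchanges the ethylidene end for an isopropylidene end and releases volatile but-2-ene; the quaternary centre is two bonds from the alkene and is untouched.

Step 5
Reactants: 9 (S)-limonene
Product: 10 (4S)-1-methyl-4-(prop-1-en-2-yl)-7-oxabicyclo[4.1.0]heptane (cis/trans epoxide mixture)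
Conditions: mCPBA (1.0 equiv), CH2Cl2, 0 °C
Reagents that add atoms: 3-chloroperoxybenzoic acid, OOC(=O)c1cccc(Cl)c1
Why: Prilezhaev epoxidation; the trisubstituted ring alkene is more nucleophilic than the 1,1-disubstituted isopropenyl alkene and reacts first. Both epoxide diastereomers lead to the same product in step 6.

Step 6
Reactants: 10 (4S)-limonene 1,2-oxide
Product: 12 (3S)-6-oxo-3-(prop-1-en-2-yl)heptanal, via diol 11 (not isolated)
Conditions: H5IO6 (1.2 equiv), THF/H2O (3:1), 0 °C → rt
Reagents that add atoms: water, O
Why: The acidic periodate medium hydrolyses the epoxide to the 1,2-diol, which undergoes Malaprade glycol cleavage in the same flask; the stereocentre is not involved.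

Step 7
Reactants: 12 (3S)-6-oxo-3-(prop-1-en-2-yl)heptanal
Product: 13 (5R)-2-methyl-5-(prop-1-en-2-yl)cyclopent-1-ene-1-carbaldehyde
Conditions: piperidine (0.2 equiv), AcOH (0.2 equiv), PhMe, 60 °C
Reagents that add atoms: none
Why: Intramolecular aldol condensation: the enamine of the aldehyde attacks the methyl ketone (five-membered ring, enolexo) and water is lost to the tetrasubstituted enal; the alternative modes would give seven-membered rings. The descriptor changes from S to R only through a priority change.

Step 8
Reactants: 13 (5R)-2-methyl-5-(prop-1-en-2-yl)cyclopent-1-ene-1-carbaldehyde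
Product: 14 (1R,2R,5S)-5-methyl-2-(prop-1-en-2-yl)-6-oxabicyclo[3.1.0]hexane-1-carbaldehyde
Conditions: 30% aq. H2O2, NaOH (cat.), MeOH, 0 °C
Reagents that add atoms: hydrogen peroxide, OO
Why: Weitz–Scheffer nucleophilic epoxidation: hydroperoxide adds reversibly to the β-carbon and the enolate closes the oxirane at the α-carbon, which should be easy only on the face away from the adjacent isopropenyl group, so oxygen enters anti to it. The nucleophilic oxidant does not attack the isolated isopropenyl alkene.

Step 9
Reactants: 14 epoxy aldehyde; 15 methyl (triphenylphosphoranylidene)acetate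
Product: 16 methyl (2E)-3-[(1R,2R,5S)-5-methyl-2-(prop-1-en-2-yl)-6-oxabicyclo[3.1.0]hexan-1-yl]prop-2-enoate
Conditions: CH2Cl2, rt → 40 °C
Reagents that add atoms: none
Why: Wittig olefination with a stabilised ylide, (E)-selective and neutral, so the epoxide and the α-quaternary aldehyde are not disturbed.

Step 10
Reactants: 16 epoxy enoate
Product: 17 methyl (2E)-3-[(1R,2S,5S)-2-hydroxy-2-methyl-5-(prop-1-en-2-yl)cyclopentyl]prop-2-enoate
Conditions: Pd2(dba)3·CHCl3 (2.5 mol %), n-Bu3P (10 mol %), HCO2H (5 equiv), Et3N (2 equiv), 1,4-dioxane, rt
Reagents that add atoms: none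
Why: Palladium-catalysed formate hydrogenolysis of an alkenyl oxirane: zerovalent palladium ionises the allylic C–O bond with inversion, the formate on palladium loses CO2, and hydride passes from the metal to the ring terminus of the π-allyl unit on the face opposite the departed oxygen, restoring the conjugated (E)-enoate. Net inversion at C1′ puts the chain cis to the tertiary hydroxyl and trans to isopropenyl; the reaction type is established for 4,5-epoxy-2-enoates with a fully substituted 4-carbon.

Step 11
Reactants: 17 hydroxy enoate
Product: 19 (4aR,5S,7aS)-7a-methyl-5-(prop-1-en-2-yl)hexahydrocyclopenta[b]pyran-2(3H)-one, via hydroxy ester 18 (not isolated)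
Conditions: Mg turnings, MeOH, 0 °C → rt; then PPTS (0.1 equiv), PhMe, 60 °C
Reagents that add atoms: none
Why: Dissolving-metal conjugate reduction (Mg/MeOH) reduces only the enoate alkene and leaves the isolated 1,1-disubstituted alkene; the cis δ-hydroxy ester 18 then lactonises under mild acid catalysis. Only the cis isomer can close, so lactonisation also confirms the relative configuration.

Step 12
Reactants: 8 methyl (2S)-2-acetyl-2,5-dimethylhex-4-enoate; 19 ring B lactone
Product: 21 (6R)-3,5-dihydroxy-4-{[(1R,2S,5S)-2-hydroxy-2-methyl-5-(prop-1-en-2-yl)cyclopentyl]methyl}-6-methyl-6-(3-methylbut-2-en-1-yl)cyclohexa-2,4-dien-1-one, via hydroxy diketo ester 20 (not isolated)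
Conditions: 8 (1.1 equiv), LiN(iPr)2 (1.1 equiv), THF, −78 °C; 19 (1.0 equiv), −78 → −20 °C; LiN(iPr)2 (2.5 equiv), −78 → 0 °C; cold 1 M HCl to pH 3
Reagents that add atoms: none
Why: Keto ester 8 can be deprotonated only at the acetyl methyl group; Claisen acylation of that enolate by lactone 19 forms C2–C3 and releases the tertiary alkoxide, and further base converts the diketonate of 20 into a 1,3-diketone dianion whose terminal carbon attacks the methyl ester in a 6-exo-trig Dieckmann closure (C4–C5). No stereocentre is formed; C6 has no α-hydrogen and keeps its configuration, and the intermediate is never exposed to acid before the ring is closed.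

Step 13
Reactants: 21 trione; 22 (R)-2-methylbutanoic acid
Product: 24 (6R)-3,5-dihydroxy-4-{[(1R,2S,5S)-2-hydroxy-2-methyl-5-(prop-1-en-2-yl)cyclopentyl]methyl}-6-methyl-6-(3-methylbut-2-en-1-yl)-2-[(2R)-2-methylbutanoyl]cyclohexa-2,4-dien-1-one, via enol ester 23 (not isolated)
Conditions: DCC (1.2 equiv), DMAP (1.3 equiv), CH2Cl2, 0 °C → rt
Reagents that add atoms: none
Why: Carbodiimide activation gives enol ester 23, and DMAP transfers the acyl group from oxygen to C2, the only unsubstituted carbon between two carbonyls (Steglich-type O-to-C acyl migration, known for cyclic 1,3-diones and 1,3,5-triones); the acidic product is held as its DMAP salt. The tertiary alcohol is too hindered to be acylated at this temperature, and the low temperature should limit enolisation of the acyl donor so that the (R) centre is kept.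

## Compound list

1 | ethyl 2-methyl-3-oxobutanoate (racemic) | CCOC(=O)C(C)C(C)=O | starting material
2 | (R)-but-3-en-2-ol | C=C[C@@H](C)O | starting material
3 | (2R)-but-3-en-2-yl 2-methyl-3-oxobutanoate (both α-epimers) | C=C[C@@H](C)OC(=O)C(C)C(C)=O | intermediate
4 | dilithium dienolate of 3 (α-methyl cis to the allylic ester oxygen, lithium bridging the enolate oxygens; formed in the flask in step 2) | C=C[C@@H](C)O/C([O-])=C(\C)C([O-])=C.[Li+].[Li+] | intermediate
5 | (2S,4E)-2-acetyl-2-methylhex-4-enoic acid | OC(=O)[C@@](C)(C/C=C/C)C(C)=O | intermediate
6 | methyl (2S,4E)-2-acetyl-2-methylhex-4-enoate | COC(=O)[C@@](C)(C/C=C/C)C(C)=O | intermediate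
7 | 2-methylbut-2-ene | CC=C(C)C | starting material
8 | methyl (2S)-2-acetyl-2,5-dimethylhex-4-enoate | COC(=O)[C@@](C)(CC=C(C)C)C(C)=O | intermediate
9 | (S)-limonene, (4S)-1-methyl-4-(prop-1-en-2-yl)cyclohex-1-ene | CC1=CC[C@H](CC1)C(C)=C | starting material
10 | (4S)-1-methyl-4-(prop-1-en-2-yl)-7-oxabicyclo[4.1.0]heptane (cis/trans mixture at the epoxide) | CC12OC1C[C@H](CC2)C(C)=C | intermediate
11 | (4S)-1-methyl-4-(prop-1-en-2-yl)cyclohexane-1,2-diol (diastereomer mixture; formed in the flask in step 6) | CC1(O)C(O)C[C@H](CC1)C(C)=C | intermediate
12 | (3S)-6-oxo-3-(prop-1-en-2-yl)heptanal | O=CC[C@H](CCC(C)=O)C(C)=C | intermediate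
13 | (5R)-2-methyl-5-(prop-1-en-2-yl)cyclopent-1-ene-1-carbaldehyde | O=CC1=C(C)CC[C@@H]1C(C)=C | intermediate
14 | (1R,2R,5S)-5-methyl-2-(prop-1-en-2-yl)-6-oxabicyclo[3.1.0]hexane-1-carbaldehyde | O=C[C@]12O[C@@]1(C)CC[C@@H]2C(C)=C | intermediate
15 | methyl (triphenylphosphoranylidene)acetate | COC(=O)C=P(c1ccccc1)(c1ccccc1)c1ccccc1 | starting material
16 | methyl (2E)-3-[(1R,2R,5S)-5-methyl-2-(prop-1-en-2-yl)-6-oxabicyclo[3.1.0]hexan-1-yl]prop-2-enoate | COC(=O)/C=C/[C@]12O[C@@]1(C)CC[C@@H]2C(C)=C | intermediate
17 | methyl (2E)-3-[(1R,2S,5S)-2-hydroxy-2-methyl-5-(prop-1-en-2-yl)cyclopentyl]prop-2-enoate | C=C(C)[C@H]1CC[C@](C)(O)[C@@H]1/C=C/C(=O)OC | intermediate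
18 | methyl 3-[(1R,2S,5S)-2-hydroxy-2-methyl-5-(prop-1-en-2-yl)cyclopentyl]propanoate (formed in the flask in step 11) | C=C(C)[C@H]1CC[C@](C)(O)[C@@H]1CCC(=O)OC | intermediate
19 | (4aR,5S,7aS)-7a-methyl-5-(prop-1-en-2-yl)hexahydrocyclopenta[b]pyran-2(3H)-one | C=C(C)[C@H]1CC[C@]2(C)OC(=O)CC[C@H]12 | intermediate
20 | methyl (2S)-7-[(1R,2S,5S)-2-hydroxy-2-methyl-5-(prop-1-en-2-yl)cyclopentyl]-2-methyl-2-(3-methylbut-2-en-1-yl)-3,5-dioxoheptanoate (present as its lithium salt in the flask in step 12; drawn neutral) | C=C(C)[C@H]1CC[C@](C)(O)[C@@H]1CCC(=O)CC(=O)[C@](C)(CC=C(C)C)C(=O)OC | intermediate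
21 | (6R)-3,5-dihydroxy-4-{[(1R,2S,5S)-2-hydroxy-2-methyl-5-(prop-1-en-2-yl)cyclopentyl]methyl}-6-methyl-6-(3-methylbut-2-en-1-yl)cyclohexa-2,4-dien-1-one (one enol form of the trione) | C=C(C)[C@H]1CC[C@](C)(O)[C@@H]1CC1=C(O)[C@@](C)(CC=C(C)C)C(=O)C=C1O | intermediate
22 | (R)-2-methylbutanoic acid | CC[C@@H](C)C(=O)O | starting material
23 | (4R)-5-hydroxy-6-{[(1R,2S,5S)-2-hydroxy-2-methyl-5-(prop-1-en-2-yl)cyclopentyl]methyl}-4-methyl-4-(3-methylbut-2-en-1-yl)-3-oxocyclohexa-1,5-dien-1-yl (2R)-2-methylbutanoate (formed in the flask in step 13; drawn as the ester of the enol oxygen next to the ring CH, the isomers on the other enol oxygens converge on the same product) | C=C(C)[C@H]1CC[C@](C)(O)[C@@H]1CC1=C(O)[C@@](C)(CC=C(C)C)C(=O)C=C1OC(=O)[C@H](C)CC | intermediate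
24 | (6R)-3,5-dihydroxy-4-{[(1R,2S,5S)-2-hydroxy-2-methyl-5-(prop-1-en-2-yl)cyclopentyl]methyl}-6-methyl-6-(3-methylbut-2-en-1-yl)-2-[(2R)-2-methylbutanoyl]cyclohexa-2,4-dien-1-one (CNP0299585.1) | C=C(C)[C@H]1CC[C@](C)(O)[C@@H]1CC1=C(O)[C@@](C)(CC=C(C)C)C(=O)C(C(=O)[C@H](C)CC)=C1O | target

## Step count and least certain steps

Total step count: 13 (steps 1–4 to fragment 8, steps 5–11 to fragment 19, steps 12 and 13 after the union). Longest linear sequence: 9 steps (steps 5–13, from 9).

**Step 2 (key step).** The dienolate may not adopt a single geometry, or part of the rearrangement may pass through the chair with an axial carbinol methyl group; either leak lowers the enantiomeric purity at the quaternary carbon. Slow rearrangement would call for heating, which invites decarboxylation on work-up.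
Fallback (sets out from 1, returns to the route at 21): the quaternary centre is set by auxiliary-controlled alkylation instead of rearrangement. Condensation of 1 with L-valine tert-butyl ester gives the enamino ester F1. Deprotonation with lithium diisopropylamide and alkylation with 1-bromo-3-methylbut-2-ene, on the face left open by the chelated valine ester, gives the imine F2; the donor ligand on lithium decides the face, so the conditions leading to the (S) series are chosen. Mild aqueous acid releases the ethyl keto ester F3 and returns the auxiliary. F3 takes the place of 8 in step 12; the open-chain intermediate is then the ethyl ester F4, which closes to 21 with loss of ethoxide.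

**Step 12.** Proton transfer from the lactone to the enolate, or reversal of the acylation, may leave the coupling incomplete. The polyanion may aggregate so that the Dieckmann closure stalls. On acidification the freed tertiary alcohol may add to the neighbouring carbonyl and dehydrate to a cyclic enol ether.
Fallback (sets out from 19, returns at 21): the electrophile and the protection are changed. Lactone 19 is opened with Me3Al and N,O-dimethylhydroxylamine hydrochloride to the hydroxy Weinreb amide F5, which is silylated (Et3SiOSO2CF3, 2,6-lutidine) to the triethylsilyl ether F6. The lithium enolate of 8 adds once to F6, since the chelated adduct can neither revert nor add twice, giving the silylated diketo ester F7. This needs only two equivalents of base for the Dieckmann closure to the silylated trione F8, and HF·pyridine then frees the alcohol to give 21.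

**Step 10.** Shielding by the isopropenyl and methyl groups on the face that palladium must approach may slow ionisation, so that β-hydride elimination to a diene or hydride delivery at the other allyl terminus competes.
Fallback (sets out from 14, returns at 17): the C1′–H bond is made by reductive cleavage next to a carbonyl group and the centre is set under thermodynamic control. Pinnick oxidation (NaClO2, NaH2PO4) gives the epoxy acid F9 and Me3SiCHN2 the epoxy ester F10. SmI2 (THF/MeOH, −78 °C) cleaves the α C–O bond to the β-hydroxy ester F11, in which C1′ is α to the ester and can be equilibrated to the trans isomer if protonation gives the cis one. Reduction with iBu2AlH at −78 °C gives the hydroxy aldehyde F12, and the Wittig reaction with 15 returns to 17.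

**Step 8.** Facial selectivity of the epoxidation may be modest, because the controlling substituent is next to the α-carbon and one carbon removed from the β-carbon where the oxidant first adds.
Fallback (sets out from 13, returns at 14): reagent control replaces substrate control. Luche reduction (NaBH4, CeCl3·7H2O) gives the allylic alcohol F13. Sharpless asymmetric epoxidation (Ti(OiPr)4, L-(+)-diethyl tartrate, t-BuOOH, 4 Å MS, −20 °C) gives the epoxy alcohol F14; this tartrate delivers oxygen to the face anti to the isopropenyl group, so catalyst and substrate agree. Dess–Martin oxidation returns to 14.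

## Further compounds

F1 | step 2 | ethyl (2Z)-3-{[(2S)-1-tert-butoxy-3-methyl-1-oxobutan-2-yl]amino}-2-methylbut-2-enoate | CCOC(=O)/C(C)=C(/C)N[C@@H](C(C)C)C(=O)OC(C)(C)C
F2 | step 2 | ethyl (2S)-2-{1-[(2S)-1-tert-butoxy-3-methyl-1-oxobutan-2-yl]iminoethyl}-2,5-dimethylhex-4-enoate | CCOC(=O)[C@@](C)(CC=C(C)C)C(C)=N[C@@H](C(C)C)C(=O)OC(C)(C)C
F3 | step 2 | ethyl (2S)-2-acetyl-2,5-dimethylhex-4-enoate | CCOC(=O)[C@@](C)(CC=C(C)C)C(C)=O
F4 | step 2 | ethyl (2S)-7-[(1R,2S,5S)-2-hydroxy-2-methyl-5-(prop-1-en-2-yl)cyclopentyl]-2-methyl-2-(3-methylbut-2-en-1-yl)-3,5-dioxoheptanoate | C=C(C)[C@H]1CC[C@](C)(O)[C@@H]1CCC(=O)CC(=O)[C@](C)(CC=C(C)C)C(=O)OCC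
F5 | step 12 | 3-[(1R,2S,5S)-2-hydroxy-2-methyl-5-(prop-1-en-2-yl)cyclopentyl]-N-methoxy-N-methylpropanamide | C=C(C)[C@H]1CC[C@](C)(O)[C@@H]1CCC(=O)N(C)OC
F6 | step 12 | N-methoxy-N-methyl-3-[(1R,2S,5S)-2-methyl-5-(prop-1-en-2-yl)-2-(triethylsilyloxy)cyclopentyl]propanamide | C=C(C)[C@H]1CC[C@](C)(O[Si](CC)(CC)CC)[C@@H]1CCC(=O)N(C)OC
F7 | step 12 | methyl (2S)-2-methyl-2-(3-methylbut-2-en-1-yl)-7-[(1R,2S,5S)-2-methyl-5-(prop-1-en-2-yl)-2-(triethylsilyloxy)cyclopentyl]-3,5-dioxoheptanoate | C=C(C)[C@H]1CC[C@](C)(O[Si](CC)(CC)CC)[C@@H]1CCC(=O)CC(=O)[C@](C)(CC=C(C)C)C(=O)OC
F8 | step 12 | (6R)-3,5-dihydroxy-6-methyl-6-(3-methylbut-2-en-1-yl)-4-{[(1R,2S,5S)-2-methyl-5-(prop-1-en-2-yl)-2-(triethylsilyloxy)cyclopentyl]methyl}cyclohexa-2,4-dien-1-one | C=C(C)[C@H]1CC[C@](C)(O[Si](CC)(CC)CC)[C@@H]1CC1=C(O)[C@@](C)(CC=C(C)C)C(=O)C=C1O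
F9 | step 10 | (1R,2R,5S)-5-methyl-2-(prop-1-en-2-yl)-6-oxabicyclo[3.1.0]hexane-1-carboxylic acid | OC(=O)[C@]12O[C@@]1(C)CC[C@@H]2C(C)=C
F10 | step 10 | methyl (1R,2R,5S)-5-methyl-2-(prop-1-en-2-yl)-6-oxabicyclo[3.1.0]hexane-1-carboxylate | COC(=O)[C@]12O[C@@]1(C)CC[C@@H]2C(C)=C
F11 | step 10 | methyl (1R,2S,5S)-2-hydroxy-2-methyl-5-(prop-1-en-2-yl)cyclopentane-1-carboxylate | C=C(C)[C@H]1CC[C@](C)(O)[C@@H]1C(=O)OC
F12 | step 10 | (1R,2S,5S)-2-hydroxy-2-methyl-5-(prop-1-en-2-yl)cyclopentane-1-carbaldehyde | C=C(C)[C@H]1CC[C@](C)(O)[C@@H]1C=O
F13 | step 8 | [(5R)-2-methyl-5-(prop-1-en-2-yl)cyclopent-1-en-1-yl]methanol | OCC1=C(C)CC[C@@H]1C(C)=C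
F14 | step 8 | [(1S,2R,5S)-5-methyl-2-(prop-1-en-2-yl)-6-oxabicyclo[3.1.0]hexan-1-yl]methanol | OC[C@]12O[C@@]1(C)CC[C@@H]2C(C)=C
A1 | alternative 1 | methyl (2R,8R)-2,8-dimethyl-2-(3-methylbut-2-en-1-yl)-4-{[(1R,2S,5S)-2-methyl-5-(prop-1-en-2-yl)-2-(triethylsilyloxy)cyclopentyl]methyl}-3,5,7-trioxodecanoate (epimers at C4) | C=C(C)[C@H]1CC[C@](C)(O[Si](CC)(CC)CC)[C@@H]1CC(C(=O)CC(=O)[C@H](C)CC)C(=O)[C@@](C)(CC=C(C)C)C(=O)OC
A2 | alternative 1 | triethylsilyl ether of the target at the tertiary alcohol | C=C(C)[C@H]1CC[C@](C)(O[Si](CC)(CC)CC)[C@@H]1CC1=C(O)[C@@](C)(CC=C(C)C)C(=O)C(C(=O)[C@H](C)CC)=C1O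
A3 | alternative 2 | 2-methyl-2-(3-methylbut-2-en-1-yl)cyclohexane-1,3-dione | CC1(CC=C(C)C)C(=O)CCCC1=O
A4 | alternative 2 | (2S,3S)-3-hydroxy-2-methyl-2-(3-methylbut-2-en-1-yl)cyclohexan-1-one | O=C1[C@@](C)(CC=C(C)C)[C@@H](O)CCC1
A5 | alternative 3 | (6R)-3,5-dihydroxy-4-[(2E,6E)-8-hydroxy-3,7-dimethylocta-2,6-dien-1-yl]-6-methyl-6-(3-methylbut-2-en-1-yl)-2-[(2R)-2-methylbutanoyl]cyclohexa-2,4-dien-1-one | OC/C(C)=C/CC/C(C)=C/CC1=C(O)[C@@](C)(CC=C(C)C)C(=O)C(C(=O)[C@H](C)CC)=C1O
A6 | alternative 3 | cis-fused cyclopenta-pyrano tricycle, the cyclic enol ether between the tertiary oxygen and the ring A enol carbon next to the quaternary centre | C=C(C)[C@H]1CC[C@](C)(O3)[C@@H]1CC1=C3[C@@](C)(CC=C(C)C)C(=O)C(C(=O)[C@H](C)CC)=C1O
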